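**Assumptions (one line each)**
- Stereodescriptors read from the target SMILES: chroman C2 is (R) and the side-chain carbinol is (R).
- Bromination of **1** is assumed to occur at C5, ortho to F and meta to CHO.
- The Julia–Kocienski step is assumed to give the E-alkene as the major isomer, with the Z isomer separable.

## Retrosynthesis
1. The target comes from global desilylation of **19**. The Cη=Cθ E-trisubstituted alkene next to the carbinol is disconnected by Julia–Kocienski olefination of aldehyde **12** with PT-sulfone **18**. The carbinol (R) centre comes from (R)-epichlorohydrin.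
2. Aldehyde **12** comes from a Johnson–Claisen [3,3]-sigmatropic rearrangement of the isopropenyl carbinol **10**. This is the key bond-forming step: it sets the E-Cγ=Cδ(Me) alkene and adds the CH2CH2C(O) unit in one operation. Carbinol **10** comes from aldehyde **9**, made by oxidative removal of the prenyl terminus of chroman **5**.
3. Chroman **5** is the only ring formed. It comes from intramolecular SNAr of the tertiary alkoxide of **4** on a fluoroarene, so the C2–O bond is never broken. Alcohol **4** comes from hydroboration/Suzuki coupling of (R)-linalool with aryl bromide **2**. The phenol is revealed by Baeyer–Villiger oxidation of the activating CHO.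

## Route

**Step 1**
Reactants: **1** 4-fluoro-3-methylbenzaldehyde
Product: **2** 3-bromo-4-fluoro-5-methylbenzaldehyde
Conditions: NBS (1.1 equiv), conc. H2SO4, 25 °C, 12 h
Reagents that add atoms: N-bromosuccinimide, O=C1CCC(=O)N1Br
Why: Electrophilic aromatic bromination; F directs ortho and CHO directs meta, so Br enters C5; there is no stereocentre.

**Step 2**
Reactants: **3** (R)-(−)-linalool; **2**
Product: **4** 4-fluoro-3-[(3R)-3-hydroxy-3,7-dimethyloct-6-en-1-yl]-5-methylbenzaldehyde
Conditions: 9-BBN (2.1 equiv), THF, 0→25 °C, 3 h; then **2** (0.9 equiv), Pd(dppf)Cl2 (5 mol%), aq. K3PO4, THF, 65 °C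
Reagents that add atoms: none
Why: 9-BBN hydroborates the monosubstituted vinyl group selectively (the first equivalent caps the tertiary OH), and the primary alkyl-9-BBN then undergoes B-alkyl Suzuki–Miyaura coupling; the carbinol stereocentre is untouched.

**Step 3**
Reactants: **4**
Product: **5** (2R)-2,8-dimethyl-2-(4-methylpent-3-en-1-yl)chromane-6-carbaldehyde
Conditions: NaH (1.5 equiv), DMF, 0→80 °C, 4 h
Reagents that add atoms: none
Why: Intramolecular SNAr (addition–elimination) of the tertiary alkoxide on the fluoroarene activated by para-CHO closes the pyran ring. The C–O bond at the quaternary carbon is never cleaved, so linalool's (R) configuration carries through.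

**Step 4**
Reactants: **5**
Product: **6** (2S)-2-[2-(3,3-dimethyloxiran-2-yl)ethyl]-2,8-dimethylchroman-6-yl formate
Conditions: mCPBA (2.6 equiv), NaHCO3, CH2Cl2, 0→25 °C, 6 h
Reagents that add atoms: mCPBA, OOC(=O)c1cccc(Cl)c1 (supplies the epoxide O and the formate O)
Why: Prilezhaev epoxidation of the trisubstituted alkene plus Baeyer–Villiger oxidation of the p-alkoxy aryl aldehyde to the aryl formate. The epoxide stereocentres are a mixture that is destroyed in step 7, and C2 is untouched (the CIP label R→S is only a priority change).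

**Step 5**
Reactants: **6**
Product: **7** (2S)-2-[2-(3,3-dimethyloxiran-2-yl)ethyl]-2,8-dimethylchroman-6-ol
Conditions: K2CO3 (1.5 equiv), MeOH, 0 °C, 30 min
Reagents that add atoms: none
Why: Methanolysis of the aryl formate releases the phenol; the trisubstituted epoxide survives cold, mild base.

**Step 6**
Reactants: **7**
Product: **8** TBS aryl ether of **7**
Conditions: TBSCl (1.2 equiv), imidazole, DMF, 25 °C, 2 h
Reagents that add atoms: TBSCl, C[Si](C)(Cl)C(C)(C)C
Why: Silylation protects the phenol against periodate oxidation and against the Grignard and orthoester steps.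

**Step 7**
Reactants: **8**
Product: **9** 3-[(2S)-6-(TBSO)-2,8-dimethylchroman-2-yl]propanal
Conditions: H5IO6 (1.5 equiv), THF/H2O, 0 °C, 1 h
Reagents that add atoms: water, O (its O ends up as one carbonyl oxygen via the intermediate diol)
Why: Malaprade-type glycol cleavage (epoxide → diol → carbonyl pair) removes the terminal CMe2 as acetone and leaves the aldehyde; the chroman ether is acid-stable.

**Step 8**
Reactants: **9**
Product: **10** 5-[(2S)-6-(TBSO)-2,8-dimethylchroman-2-yl]-2-methylpent-1-en-3-ol (about 1:1 epimers at the carbinol)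
Conditions: isopropenylMgBr (1.5 equiv), THF, −78→0 °C, 1 h
Reagents that add atoms: isopropenylmagnesium bromide, C=C(C)[Mg]Br
Why: 1,2-Grignard addition gives the allylic alcohol; the new carbinol centre becomes sp2 in step 9, so its configuration is irrelevant.

**Step 9 (key step)**
Reactants: **10**
Product: **11** ethyl (4E)-7-[(2R)-6-(TBSO)-2,8-dimethylchroman-2-yl]-4-methylhept-4-enoate
Conditions: CH3C(OEt)3 (10 equiv), EtCO2H (5 mol%), 140 °C, sealed tube, 4 h
Reagents that add atoms: triethyl orthoacetate, CC(OCC)(OCC)OCC (supplies CH2CO2Et)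
Why: Johnson–Claisen [3,3]-sigmatropic rearrangement; in the chair transition state the large CH2CH2-chromanyl group is pseudo-equatorial, giving the E-trisubstituted alkene. No new stereocentre forms and C2 is not involved.

**Step 10**
Reactants: **11**
Product: **12** (4E)-7-[(2R)-6-(TBSO)-2,8-dimethylchroman-2-yl]-4-methylhept-4-enal
Conditions: DIBAL-H (1.1 equiv), CH2Cl2, −78 °C, 1 h; Rochelle salt work-up
Reagents that add atoms: none
Why: Partial reduction of the ester to the aldehyde via a stable tetrahedral aluminate at −78 °C.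

**Step 11**
Reactants: **13** (R)-epichlorohydrin
Product: **14** (2R)-1-chloro-5-methylhex-4-en-2-ol
Conditions: Me2C=CHMgBr (1.1 equiv), CuI (10 mol%), THF, −30→0 °C
Reagents that add atoms: isobutenylmagnesium bromide, CC(C)=C[Mg]Br
Why: Cu-catalysed SN2 opening of the epoxide at the unhindered CH2 leaves the stereocentre untouched, so the carbinol (R) configuration comes directly from **13**.

**Step 12**
Reactants: **14**
Product: **15** (2R)-5-methyl-1-[(1-phenyl-1H-tetrazol-5-yl)thio]hex-4-en-2-ol
Conditions: PTSH (1.2 equiv), K2CO3 (2 equiv), DMF, 60 °C, 6 h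
Reagents that add atoms: 1-phenyl-1H-tetrazole-5-thiol, Sc1nnnn1-c1ccccc1
Why: Thiolate SN2 on the primary chloride (directly or via the transient epoxide, opened at its CH2 terminus); the carbinol carbon is not attacked.

**Step 13**
Reactants: **15**
Product: **16** TBS ether of **15**
Conditions: TBSCl (1.2 equiv), imidazole, DMF, 25 °C, 3 h
Reagents that add atoms: TBSCl, C[Si](C)(Cl)C(C)(C)C
Why: Protects the secondary alcohol so the next sulfone anion does not meet a free OH.

**Step 14**
Reactants: **16**
Product: **17** PT-sulfone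
Conditions: (NH4)6Mo7O24·4H2O (10 mol%), 30% H2O2 (6 equiv), EtOH, 0→25 °C, 12 h
Reagents that add atoms: hydrogen peroxide, OO (two O atoms end up on S)
Why: Mo(VI)/peroxo oxidation of sulfide to sulfone is much faster than epoxidation of the prenyl alkene.

**Step 15**
Reactants: **17**
Product: **18** PT-sulfone with an α-methyl (epimeric at the sulfone carbon)
Conditions: LiHMDS (1.05 equiv), THF, −78 °C; then MeI (1.5 equiv), −78→−20 °C
Reagents that add atoms: methyl iodide, CI
Why: α-Alkylation of the sulfone carbanion installs the Cθ methyl; the sulfone-carbon epimers are irrelevant because that carbon becomes sp2 in step 16.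

**Step 16**
Reactants: **12**; **18**
Product: **19** bis-TBS ether of the target
Conditions: KHMDS (1.3 equiv), DME, −60 °C, add **12**, warm to 25 °C
Reagents that add atoms: none
Why: Julia–Kocienski olefination (anti addition then Smiles rearrangement and loss of SO2 and PT-O⁻) gives the E-trisubstituted Cη=Cθ alkene; C_a–OTBS is not touched.

**Step 17**
Reactants: **19**
Product: **20** Sargachromanol C
Conditions: TBAF (4 equiv), THF, 0→25 °C, 6 h
Reagents that add atoms: none
Why: Fluoride removes both silyl ethers without affecting the alkenes or either stereocentre.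

## Compound list
1 | 4-fluoro-3-methylbenzaldehyde | Cc1cc(C=O)ccc1F | starting material
2 | 3-bromo-4-fluoro-5-methylbenzaldehyde | Cc1cc(C=O)cc(Br)c1F | intermediate
3 | (R)-(−)-linalool | CC(C)=CCC[C@@](C)(O)C=C | starting material
4 | 4-fluoro-3-[(3R)-3-hydroxy-3,7-dimethyloct-6-en-1-yl]-5-methylbenzaldehyde | CC(C)=CCC[C@@](C)(O)CCc1cc(C=O)cc(C)c1F | intermediate
5 | (2R)-2,8-dimethyl-2-(4-methylpent-3-en-1-yl)chromane-6-carbaldehyde | CC(C)=CCC[C@]1(C)CCc2cc(C=O)cc(C)c2O1 | intermediate
6 | (2S)-2-[2-(3,3-dimethyloxiran-2-yl)ethyl]-2,8-dimethylchroman-6-yl formate | CC1(C)OC1CC[C@]2(C)CCc3cc(OC=O)cc(C)c3O2 | intermediate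
7 | (2S)-2-[2-(3,3-dimethyloxiran-2-yl)ethyl]-2,8-dimethylchroman-6-ol | CC1(C)OC1CC[C@]2(C)CCc3cc(O)cc(C)c3O2 | intermediate
8 | TBS ether of 7 | CC1(C)OC1CC[C@]2(C)CCc3cc(O[Si](C)(C)C(C)(C)C)cc(C)c3O2 | intermediate
9 | 3-[(2S)-6-(TBSO)-2,8-dimethylchroman-2-yl]propanal | O=CCC[C@]1(C)CCc2cc(O[Si](C)(C)C(C)(C)C)cc(C)c2O1 | intermediate
10 | 5-[(2S)-6-(TBSO)-2,8-dimethylchroman-2-yl]-2-methylpent-1-en-3-ol | C=C(C)C(O)CC[C@]1(C)CCc2cc(O[Si](C)(C)C(C)(C)C)cc(C)c2O1 | intermediate
11 | ethyl (4E)-7-[(2R)-6-(TBSO)-2,8-dimethylchroman-2-yl]-4-methylhept-4-enoate | CCOC(=O)CC/C(C)=C/CC[C@]1(C)CCc2cc(O[Si](C)(C)C(C)(C)C)cc(C)c2O1 | intermediate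
12 | (4E)-7-[(2R)-6-(TBSO)-2,8-dimethylchroman-2-yl]-4-methylhept-4-enal | O=CCC/C(C)=C/CC[C@]1(C)CCc2cc(O[Si](C)(C)C(C)(C)C)cc(C)c2O1 | intermediate
13 | (R)-epichlorohydrin | ClC[C@H]1CO1 | starting material
14 | (2R)-1-chloro-5-methylhex-4-en-2-ol | CC(C)=CC[C@@H](O)CCl | intermediate
15 | (2R)-5-methyl-1-[(1-phenyltetrazol-5-yl)thio]hex-4-en-2-ol | CC(C)=CC[C@@H](O)CSc1nnnn1-c1ccccc1 | intermediate
16 | TBS ether of 15 | CC(C)=CC[C@@H](O[Si](C)(C)C(C)(C)C)CSc1nnnn1-c1ccccc1 | intermediate
17 | PT-sulfone | CC(C)=CC[C@@H](O[Si](C)(C)C(C)(C)C)CS(=O)(=O)c1nnnn1-c1ccccc1 | intermediate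
18 | α-methyl PT-sulfone | CC(C)=CC[C@@H](O[Si](C)(C)C(C)(C)C)C(C)S(=O)(=O)c1nnnn1-c1ccccc1 | intermediate
19 | bis-TBS ether of the target | CC(C)=CC[C@@H](O[Si](C)(C)C(C)(C)C)/C(C)=C/CC/C(C)=C/CC[C@]1(C)CCc2cc(O[Si](C)(C)C(C)(C)C)cc(C)c2O1 | intermediate
20 | Sargachromanol C | CC(C)=CC[C@@H](O)/C(C)=C/CC/C(C)=C/CC[C@]1(C)CCc2cc(O)cc(C)c2O1 | target

Note on labels: the C2 descriptor reads S for compounds 6–10 and R for 5, 11, 12, 19 and 20 only because CIP priorities change with the side chain; the spatial arrangement at C2 never changes.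

## Summary
- Total steps: 17.
- Longest linear sequence: 12 steps (1→2→3→4→5→6→7→8→9→10→16→17); the tail branch from (R)-epichlorohydrin is 5 steps (11–15).
- Three steps most likely to fail:
  1. **Step 3 (SNAr closure).** The fluoroarene is flanked by Me and the chain, so it is hindered. *Fallback:* use an iodo/bromo analogue of the aryl partner, with OTBS already on the ring, and close the ring by Pd-catalysed intramolecular C–O coupling of the tertiary alcohol. This also removes steps 4–6.
  2. **Step 16 (Julia–Kocienski).** E/Z selectivity may be modest, and the β-silyloxy sulfone anion could eliminate. *Fallback:* Horner–Wittig with the Ph2P(O) analogue of **18**; separate the diastereomeric β-hydroxyphosphine oxides and eliminate the appropriate one stereospecifically to give E.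
  3. **Step 4 (double peracid oxidation).** Selectivity or epoxide survival may be poor. *Fallback:* use a 4-fluoro-3-methyl-nitroarene partner as the SNAr activator, then after ring closure reduce (Fe/NH4Cl), diazotise and hydrolyse to the phenol, so no peracid is needed.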